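## Structural features

The target is a trans-fused decalin (ring A: C1–C5 and C10; ring B: C5–C10; shared bond C5–C10, eudesmane numbering throughout). It carries an exocyclic methylene on C4, an angular methyl on C10, an isopropyl group on C7 and, on C6, the ester oxygen of an (E)-4-hydroxycinnamate. The four stereocentres C10, C5, C6 and C7 are contiguous along ring B: 10β-methyl, 5α-hydrogen, 6α-oxygen, 7β-isopropyl (5S,6S,7S,10R). Every ring B substituent except the axial angular methyl is therefore equatorial. The C6 oxygen is hindered, lying between the ring fusion and the isopropyl-bearing C7 and peri to C4. The fragile groups are: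

- the 1,1-disubstituted C4=C15 alkene, which acid moves into the ring;
- the C5 hydrogen for as long as C4 is a carbonyl, because it is epimerisable;
- any C4 ketone with a free or acylated C6 oxygen, which can lose that oxygen by E1cB elimination;
- the coumarate, with its free phenol, conjugated E-alkene and base-labile ester.

The real difficulty is absolute control of a quaternary C10 whose only relation to the easily made C7 centre is 1,4 across ring B, followed by setting C5 and C6 next to that quaternary carbon. The feature used is that ring B with C10 as a carbonyl carbon is achiral 4-isopropylcyclohexanone, with a mirror plane through C10 and C7. Choosing which enantiotopic α-carbon becomes C5 makes C7 stereogenic, and the C5=C10 alkene so defined is then acylated at C5 by a C1–C4 chain hanging on C10, which closes ring A.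

## Logic of the disconnections

**21 ⇒ 15 + 18 (through 20 and 19).** The acyl C–O bond to O6 is cut, and the phenol O–H is exchanged for O–Si. The ester is the only link between the terpenoid and the aromatic half, and cutting on the acyl side leaves the stereogenic, hindered C6–O bond untouched. This separates all four stereocentres (in 15) from the base- and nucleophile-sensitive cinnamate. The forward step must acylate a hindered equatorial hydroxyl without a free phenol competing, and the final desilylation must spare the ester and the exocyclic alkene.

**18 ⇒ 16 (through 17).** Only the two O–Si bonds are cut. The demand is selective hydrolysis of the silyl ester in the presence of the aryl silyl ether.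

**15 ⇒ 14.** The C6–O bond is exchanged for a C6–B bond. A boronate is oxidised with retention, does not β-eliminate and needs no protecting group, so the oxygen can stay masked until the ketone at C4 is gone. The oxidation must leave the C4=C15 alkene alone.

**14 ⇒ 13.** The C4=C15 double bond is cut back to the C4 ketone. The acid-sensitive methylene is thus made late, from the carbonyl that every earlier step needs. The methylenation must be non-basic, because C5 is epimerisable, and must cope with a hindered ketone.

**13 ⇒ 12.** The C6–B and C5–H bonds are cut, leaving a planar enone. Two adjacent stereocentres are traded for one trisubstituted alkene. The forward step must bring boron to the α face of C6, opposite the axial angular methyl, and must leave C5 with its hydrogen α (trans fusion).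

**12 ⇒ 10 (through 11).** The C10–C14 bond is cut and the C5=C6 unsaturation is moved back to C5=C10. Compound 10 has a single stereocentre. The methyl must add to C10 cis to the C7 isopropyl under 1,4-control across ring B, and the resulting enol derivative must be dehydrogenated towards C6, the only side that has a hydrogen.

**10 ⇒ 8 (through 9).** The C4–C5 bond is cut; this is the strategic bond. Ring A is opened to a monocyclic cyclohexene with a four-carbon acyl chain, and the stereochemical content shrinks to the position of one double bond relative to C7. C–C bond formation at C5 must occur before any proton-mediated shift of that double bond.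

**8 ⇒ 7 ⇒ 6.** The C–Cl and O–ethyl bonds of the acyl group are cut. The acid chloride must be made without free HCl.

**6 ⇒ 3 + 4 (through 5).** The sp2–sp3 bond C10–C1 is cut. The coupling must tolerate the ester and must form the bond exactly at the triflate carbon, so that the alkene position, and with it the chirality, is retained.

**3 ⇒ 1 (through 2).** The O–S bond is cut, and behind it the choice between two enantiotopic α-protons. Compound 1 is achiral and commercial. The deprotonation must discriminate the two axial α-protons, and the enolate must be trapped before it can equilibrate.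

## Other disconnections considered

**Alternative 1:** The cut is the transannular C5–C10 bond, giving the ten-membered (1S,2E,6E,10S)-3,7-dimethyl-10-(propan-2-yl)cyclodeca-2,6-dien-1-ol A2. In the forward direction camphorsulfonic acid protonates C1, the C10 cation is captured by C5 across the ring, and the C4 cation loses a C15 proton to give eudesm-4(15)-en-6α-ol A1, which has the same structure as 15.
- In its favour: one step forms both six-membered rings, the ring fusion, the exocyclic alkene and the free hydroxyl. Beyond the cyclisation it needs only the esterification, which is better in step economy than the chosen plan, where five steps separate 10 from 15.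
- Against it: A2 is a medium ring with two E-trisubstituted alkenes and two adjacent stereocentres, and making it enantiopure is a long synthesis in itself. Such 1,5-dienes can undergo Cope rearrangement on warming. The C6 hydroxyl is allylic to C4=C5 and may ionise under the acid. Termination can also give the ring alkene or a hydration product, and the ring conformer that cyclises decides the relation of C5 and C10 to C7.
- Comparison: both plans use a cationic C–C bond formation, but in the chosen plan that step creates no stereocentre and so has only positional selectivity to control. The price is that C10, C5 and C6 are then set in separate steps.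

**Alternative 2:** The cut is C6–C7, giving (R)-2,6-dimethyl-6-(4-methylpent-3-en-1-yl)cyclohex-1-ene-1-carbaldehyde A4. Under Me2AlCl the aldehyde adds to C7 of the side-chain alkene with transfer of an allylic methyl hydrogen to oxygen, closing ring B to (6α,7β,10β)-eudesma-4,11-dien-6-ol A3.
- In its favour: the C6 oxygen and the C7 side chain arise trans to each other in one chair-like ene step. On the introduction of the C6 oxygen this is better than the chosen plan, which needs a separate borylation and oxidation.
- Against it: the quaternary C10 of A4 must be made enantioselectively on its own, and the facial bias of the aldehyde relative to the C10 methyl must give 6α,7β. A3 also has the wrong unsaturation: its tetrasubstituted C4=C5 alkene would have to be moved contra-thermodynamically to C4=C15 while C5 receives an α-hydrogen, and the isopropenyl group must be reduced selectively.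
- Comparison: the skeleton is reached in fewer steps, but the corrections after the key step are unsolved and would outweigh that saving.

**Alternative 3:** The cut is the C5=C6 double bond, giving (3R)-3-methyl-2-methylidene-3-[(3S)-3-(propan-2-yl)pent-4-en-1-yl]cyclohexan-1-one A6. Ring-closing metathesis with the second-generation Grubbs catalyst, with loss of ethylene, gives the enone A5, which has the same structure as 12.
- In its favour: the endgame is identical with that of the chosen plan, and no cationic step or alkene-migration risk is involved. C10 and C7 are set independently by reagent control and not by 1,4-induction in a cuprate addition; on security of the C10/C7 relation it is the better plan.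
- Against it: A6 needs two separately made stereocentres. α-Methylene ketones dimerise and polymerise easily, and metathesis onto a 1,1-disubstituted electron-poor alkene is slow.
- Comparison: the chosen plan reaches the same enone in seven steps from commercial materials with a single asymmetric operation. Alternative 3 would need at least as many steps and two asymmetric operations, so it is equal after the key step and longer before it.

Key step: step 5

Assumption (sense of induction): lithium (S,S)-bis(1-phenylethyl)amide is taken to remove the α-proton that leads to the (R)-enolate 2, by analogy with other 4-alkylcyclohexanones; if the sense is the reverse for this substrate, the equally available (R,R)-amine is used and nothing else changes.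

## Route

Step 1
Reactants: 1 4-isopropylcyclohexanone
Product: 3 (R)-4-isopropylcyclohex-1-en-1-yl trifluoromethanesulfonate, via lithium enolate 2 (not isolated)
Conditions: (S,S)-bis(1-phenylethyl)amine·HCl (1.1 equiv), n-BuLi (2.2 equiv), THF, −78 °C; 1 added slowly, −78 °C; PhNTf2 (1.2 equiv), −78 → 0 °C
Reagents that add atoms: N-phenylbis(trifluoromethanesulfonimide), O=S(=O)(N(c1ccccc1)S(=O)(=O)C(F)(F)F)C(F)(F)F
Why: Enantioselective deprotonation by a chiral lithium amide, in which the base as its mixed aggregate with LiCl (formed from the hydrochloride) should discriminate the two enantiotopic axial α-protons of the chair with equatorial isopropyl; this makes C7 stereogenic. The enolate cannot racemise without a proton source because its chirality lies in the position of the double bond, and O-triflation fixes it.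

Step 2
Reactants: 3 (R)-4-isopropylcyclohex-1-en-1-yl trifluoromethanesulfonate; 4 ethyl 4-bromobutanoate
Product: 6 ethyl 4-[(R)-4-isopropylcyclohex-1-en-1-yl]butanoate, via alkylzinc bromide 5 (not isolated)
Conditions: 4, Zn dust, LiCl, cat. BrCH2CH2Br/Me3SiCl, THF, 50 °C; then 3, Pd(PPh3)4 (5 mol %), THF, 50 °C
Reagents that add atoms: none
Why: Negishi coupling: zerovalent palladium inserts into the vinyl C–O bond, the ester-bearing primary alkylzinc transmetalates, and reductive elimination forms C10–C1 at the triflate carbon, so the alkene position and the configuration are retained.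

Step 3
Reactants: 6 ethyl 4-[(R)-4-isopropylcyclohex-1-en-1-yl]butanoate
Product: 7 4-[(R)-4-isopropylcyclohex-1-en-1-yl]butanoic acid
Conditions: LiOH, THF–MeOH–H2O, rt; cold 0.5 M HCl to pH 4, extraction
Reagents that add atoms: lithium hydroxide, [Li+].[OH-]
Why: Ester saponification; the brief, cold and only mildly acidic work-up avoids protonation of the trisubstituted alkene, which could shift it or lead to lactonisation.

Step 4
Reactants: 7 4-[(R)-4-isopropylcyclohex-1-en-1-yl]butanoic acid
Product: 8 4-[(R)-4-isopropylcyclohex-1-en-1-yl]butanoyl chloride
Conditions: (COCl)2 (1.1 equiv), pyridine (1.1 equiv), hexane–CH2Cl2, 0 °C; filtered under argon, concentrated, used at once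
Reagents that add atoms: oxalyl chloride, O=C(Cl)C(=O)Cl
Why: Acid chloride formation through the mixed oxalic anhydride; pyridine binds the HCl as an insoluble salt, so the alkene whose position carries the chirality never meets free acid.

Step 5
Reactants: 8 4-[(R)-4-isopropylcyclohex-1-en-1-yl]butanoyl chloride
Product: 10 (7R)-7-isopropyl-3,4,5,6,7,8-hexahydronaphthalen-1(2H)-one, via beta-chloro ketone 9 (not isolated)
Conditions: SnCl4 (1.2 equiv), 2,6-di-tert-butyl-4-methylpyridine (0.2 equiv), CH2Cl2, −78 → −40 °C; cold aq. NaHCO3; crude in CH2Cl2, DBU (1.5 equiv), 0 °C → rt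
Reagents that add atoms: none
Why: SnCl4 ionises the acid chloride of 8 to an acylium ion, whose carbon C4 attacks C5, the unsubstituted carbon of the C5=C10 alkene, so that the charge develops at tertiary C10. The closest known reaction type is the Lewis-acid-mediated intramolecular acylation of an alkene by a tethered acid chloride (aliphatic Friedel–Crafts or Darzens–Nenitzescu acylation), which turns cyclohexenylalkanoyl chlorides into bicyclic enones. Ring A closes in the 6-endo mode, the attacked alkene lying inside the new six-membered ring; the 5-exo mode would put the charge on secondary C5 and give a spiro ketone, so polarisation and ring size point the same way. Chloride from SnCl5− captures C10 to give 9, so no free acid is released while unreacted 8 is present; DBU then removes HCl by E1cB and draws any β,γ-unsaturated isomer into the tetrasubstituted conjugated position. No stereocentre is created: C5 and C10 end planar, the centres of 9 are erased, and C7 is remote and untouched. The selectivity needed is positional, because a proton-mediated shift of the double bond to C9=C10 before acylation would exchange the two enantiotopic α-carbons and lower the enantiomeric purity. It is secured by the intramolecular rate at −78 °C, by an aprotic Lewis acid, by the hindered pyridine as proton trap and by having made 8 without free HCl. Once C4–C5 exists, the configuration is written into the connectivity and cannot be lost.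

Step 6
Reactants: 10 (7R)-7-isopropyl-3,4,5,6,7,8-hexahydronaphthalen-1(2H)-one
Product: 11 {[(4aR,7R)-7-isopropyl-4a-methyl-2,3,4,4a,5,6,7,8-octahydronaphthalen-1-yl]oxy}trimethylsilane
Conditions: Me2CuLi (from CuI and MeLi, 1.5 equiv), Me3SiCl (3 equiv), THF, −78 → −30 °C; Et3N; pentane, cold aq. NaHCO3
Reagents that add atoms: lithium dimethylcuprate, [Li+].C[Cu-]C; chlorotrimethylsilane, C[Si](C)(C)Cl
Why: Silyl-chloride-accelerated cuprate conjugate addition to a tetrasubstituted enone. The methyl should enter C10 axially on the ring B half-chair that keeps the C7 isopropyl pseudo-equatorial, the only approach that leads directly to a chair; this places it on the β face, cis to the isopropyl (10R). The silyl enol ether stores the C4=C5 enolate regiochemistry for the next step.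

Step 7
Reactants: 11 {[(4aR,7R)-7-isopropyl-4a-methyl-2,3,4,4a,5,6,7,8-octahydronaphthalen-1-yl]oxy}trimethylsilane
Product: 12 (4aR,7S)-7-isopropyl-4a-methyl-3,4,4a,5,6,7-hexahydronaphthalen-1(2H)-one
Conditions: Pd(OAc)2 (1.1 equiv), MeCN, rt → 40 °C
Reagents that add atoms: none
Why: Saegusa oxidation: divalent palladium forms the C5-bound enolate, and β-hydride elimination can occur only towards C6 because C10 is quaternary, giving the C5=C6 enone. The C7 descriptor changes to S only because the priorities change.

Step 8
Reactants: 12 (4aR,7S)-7-isopropyl-4a-methyl-3,4,4a,5,6,7-hexahydronaphthalen-1(2H)-one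
Product: 13 (4aR,7R,8S,8aR)-7-isopropyl-4a-methyl-8-(4,4,5,5-tetramethyl-1,3,2-dioxaborolan-2-yl)octahydronaphthalen-1(2H)-one
Conditions: B2pin2 (1.2 equiv), CuCl (5 mol %), NaOtBu (10 mol %), bis[2-(diphenylphosphino)phenyl] ether (5 mol %), MeOH (2 equiv), THF, rt; then DBU (0.2 equiv), rt
Reagents that add atoms: bis(pinacolato)diboron, CC1(C)OB(OC1(C)C)B1OC(C)(C)C(C)(C)O1
Why: Copper-catalysed conjugate borylation: the boryl–copper species should add to C6 from the α face, because the β face is closed by the axial angular methyl in a 1,3-relation to C6. C5 is protonated by methanol, and the catalytic DBU lets C5 settle in the trans-fused arrangement (H5α, C4 equatorial on ring B), which is expected to be the more stable. The boronate is a masked hydroxyl that cannot β-eliminate.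

Step 9
Reactants: 13 (4aR,7R,8S,8aR)-7-isopropyl-4a-methyl-8-(4,4,5,5-tetramethyl-1,3,2-dioxaborolan-2-yl)octahydronaphthalen-1(2H)-one
Product: 14 2-[(1S,2R,4aR,8aS)-2-isopropyl-4a-methyl-8-methylidenedecahydronaphthalen-1-yl]-4,4,5,5-tetramethyl-1,3,2-dioxaborolane
Conditions: Cp2TiMe2 (3 equiv), toluene–THF, 65 °C, dark
Reagents that add atoms: dimethyltitanocene, C[Ti](C)(C1C=CC=C1)C1C=CC=C1
Why: Petasis methylenation through titanocene methylidene and an oxatitanacyclobutane; the reagent is non-basic, so the C5 hydrogen next to the ketone is not epimerised, and the boronate ester is inert to it.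

Step 10
Reactants: 14 2-[(1S,2R,4aR,8aS)-2-isopropyl-4a-methyl-8-methylidenedecahydronaphthalen-1-yl]-4,4,5,5-tetramethyl-1,3,2-dioxaborolane
Product: 15 (1S,2S,4aR,8aS)-2-isopropyl-4a-methyl-8-methylidenedecahydronaphthalen-1-ol
Conditions: 30% H2O2, 3 M NaOH, THF, 0 °C → rt
Reagents that add atoms: hydrogen peroxide, OO
Why: Oxidation of the C–B bond by 1,2-migration of C6 from boron to peroxide oxygen with retention, giving the 6α (equatorial) alcohol; alkaline peroxide does not attack the unactivated 1,1-disubstituted alkene, and with no ketone left neither retro-aldol cleavage nor elimination is possible.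

Step 11
Reactants: 16 p-coumaric acid
Product: 18 (E)-3-[4-(tert-butyldimethylsilyloxy)phenyl]prop-2-enoic acid, via bis-silyl derivative 17 (not isolated)
Conditions: t-BuMe2SiCl (2.4 equiv), imidazole (5 equiv), DMF, rt; then AcOH–THF–H2O, rt
Reagents that add atoms: tert-butyldimethylsilyl chloride, CC(C)(C)[Si](C)(C)Cl
Why: Silylation of both acidic sites, then selective hydrolysis of the much more labile silyl ester under mild acid, which leaves the aryl silyl ether and the E-alkene intact.

Step 12
Reactants: 15 (1S,2S,4aR,8aS)-2-isopropyl-4a-methyl-8-methylidenedecahydronaphthalen-1-ol; 18 (E)-3-[4-(tert-butyldimethylsilyloxy)phenyl]prop-2-enoic acid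
Product: 20 (1S,2S,4aR,8aS)-2-isopropyl-4a-methyl-8-methylidenedecahydronaphthalen-1-yl (E)-3-[4-(tert-butyldimethylsilyloxy)phenyl]prop-2-enoate, via mixed anhydride 19 (not isolated)
Conditions: 18, 2,4,6-trichlorobenzoyl chloride, Et3N, THF, rt; then 15, DMAP, toluene, rt → 50 °C
Reagents that add atoms: none
Why: Yamaguchi esterification: DMAP attacks the unshielded cinnamoyl carbonyl of the mixed anhydride, and the acylpyridinium acylates the hindered equatorial hydroxyl. The bond formed is acyl–O, so C6 keeps its configuration, and the conditions contain no acid that could move the exocyclic alkene.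

Step 13
Reactants: 20 (1S,2S,4aR,8aS)-2-isopropyl-4a-methyl-8-methylidenedecahydronaphthalen-1-yl (E)-3-[4-(tert-butyldimethylsilyloxy)phenyl]prop-2-enoate
Product: 21 (1S,2S,4aR,8aS)-2-isopropyl-4a-methyl-8-methylidenedecahydronaphthalen-1-yl (E)-3-(4-hydroxyphenyl)prop-2-enoate
Conditions: Bu4NF (1.1 equiv), AcOH (1.1 equiv), THF, 0 °C
Reagents that add atoms: none
Why: Fluoride cleavage of the aryl silyl ether; the acetic acid buffer protonates the phenoxide at once, so the hindered ester and the conjugated alkene are not exposed to base.

## Compound list

1 | 4-isopropylcyclohexanone | CC(C)C1CCC(=O)CC1 | starting material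
2 | lithium (R)-4-isopropylcyclohex-1-en-1-olate | [Li+].[O-]C1=CC[C@H](C(C)C)CC1 | intermediate (not isolated)
3 | (R)-4-isopropylcyclohex-1-en-1-yl trifluoromethanesulfonate | O=S(=O)(OC1=CC[C@H](C(C)C)CC1)C(F)(F)F | intermediate
4 | ethyl 4-bromobutanoate | CCOC(=O)CCCBr | starting material
5 | (4-ethoxy-4-oxobutyl)zinc bromide | CCOC(=O)CCC[Zn]Br | intermediate (not isolated)
6 | ethyl 4-[(R)-4-isopropylcyclohex-1-en-1-yl]butanoate | CCOC(=O)CCCC1=CC[C@H](C(C)C)CC1 | intermediate
7 | 4-[(R)-4-isopropylcyclohex-1-en-1-yl]butanoic acid | OC(=O)CCCC1=CC[C@H](C(C)C)CC1 | intermediate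
8 | 4-[(R)-4-isopropylcyclohex-1-en-1-yl]butanoyl chloride | O=C(Cl)CCCC1=CC[C@H](C(C)C)CC1 | intermediate
9 | (7R)-4a-chloro-7-isopropyloctahydronaphthalen-1(2H)-one, mixture at C4a and C8a | O=C1CCCC2(Cl)CC[C@@H](C(C)C)CC12 | intermediate (not isolated)
10 | (7R)-7-isopropyl-3,4,5,6,7,8-hexahydronaphthalen-1(2H)-one | O=C1CCCC2=C1C[C@H](C(C)C)CC2 | intermediate
11 | {[(4aR,7R)-7-isopropyl-4a-methyl-2,3,4,4a,5,6,7,8-octahydronaphthalen-1-yl]oxy}trimethylsilane | C[Si](C)(C)OC1=C2C[C@H](C(C)C)CC[C@@]2(C)CCC1 | intermediate
12 | (4aR,7S)-7-isopropyl-4a-methyl-3,4,4a,5,6,7-hexahydronaphthalen-1(2H)-one | O=C1CCC[C@]2(C)CC[C@@H](C(C)C)C=C12 | intermediate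
13 | (4aR,7R,8S,8aR)-7-isopropyl-4a-methyl-8-(4,4,5,5-tetramethyl-1,3,2-dioxaborolan-2-yl)octahydronaphthalen-1(2H)-one | O=C1CCC[C@]2(C)CC[C@@H](C(C)C)[C@H](B3OC(C)(C)C(C)(C)O3)[C@@H]12 | intermediate
14 | 2-[(1S,2R,4aR,8aS)-2-isopropyl-4a-methyl-8-methylidenedecahydronaphthalen-1-yl]-4,4,5,5-tetramethyl-1,3,2-dioxaborolane | C=C1CCC[C@]2(C)CC[C@@H](C(C)C)[C@H](B3OC(C)(C)C(C)(C)O3)[C@@H]12 | intermediate
15 | (1S,2S,4aR,8aS)-2-isopropyl-4a-methyl-8-methylidenedecahydronaphthalen-1-ol | C=C1CCC[C@]2(C)CC[C@@H](C(C)C)[C@H](O)[C@@H]12 | intermediate
16 | p-coumaric acid, (E)-3-(4-hydroxyphenyl)prop-2-enoic acid | OC(=O)/C=C/c1ccc(O)cc1 | starting material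
17 | tert-butyldimethylsilyl (E)-3-[4-(tert-butyldimethylsilyloxy)phenyl]prop-2-enoate | CC(C)(C)[Si](C)(C)OC(=O)/C=C/c1ccc(O[Si](C)(C)C(C)(C)C)cc1 | intermediate (not isolated)
18 | (E)-3-[4-(tert-butyldimethylsilyloxy)phenyl]prop-2-enoic acid | CC(C)(C)[Si](C)(C)Oc1ccc(/C=C/C(=O)O)cc1 | intermediate
19 | (E)-3-[4-(tert-butyldimethylsilyloxy)phenyl]prop-2-enoic 2,4,6-trichlorobenzoic anhydride | CC(C)(C)[Si](C)(C)Oc1ccc(/C=C/C(=O)OC(=O)c2c(Cl)cc(Cl)cc2Cl)cc1 | intermediate (not isolated)
20 | (1S,2S,4aR,8aS)-2-isopropyl-4a-methyl-8-methylidenedecahydronaphthalen-1-yl (E)-3-[4-(tert-butyldimethylsilyloxy)phenyl]prop-2-enoate | C=C1CCC[C@]2(C)CC[C@@H](C(C)C)[C@H](OC(=O)/C=C/c3ccc(O[Si](C)(C)C(C)(C)C)cc3)[C@@H]12 | intermediate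
21 | (1S,2S,4aR,8aS)-2-isopropyl-4a-methyl-8-methylidenedecahydronaphthalen-1-yl (E)-3-(4-hydroxyphenyl)prop-2-enoate | C=C1CCC[C@]2(C)CC[C@@H](C(C)C)[C@H](OC(=O)/C=C/c3ccc(O)cc3)[C@@H]12 | target

## Step count and least certain steps

Total: 13 steps. Longest linear sequence: 12 steps (steps 1–10, 12 and 13); step 11 is a one-step side branch.

**Step 5 (key step).** The most likely failure is erosion of enantiomeric purity through proton-mediated migration of the ring double bond before the C–C bond forms, because any adventitious Brønsted acid combined with SnCl4 is a very strong acid. A second risk is incomplete dehydrochlorination. The fallback sets out from 6 and returns at 10. Compound 6 would be reduced with i-Bu2AlH (CH2Cl2, −78 °C) to the aldehyde 4-[(R)-4-isopropylcyclohex-1-en-1-yl]butanal F1. With Me2AlCl (CH2Cl2, −78 → 0 °C), F1 should undergo a type 2 intramolecular carbonyl-ene reaction, the aldehyde carbon bonding to C5 while an allylic C9 hydrogen passes to oxygen, to give the homoallylic alcohol (7R)-7-isopropyl-1,2,3,4,6,7,8,8a-octahydronaphthalen-1-ol F2. Dess–Martin oxidation would give the β,γ-unsaturated ketone (7R)-7-isopropyl-3,4,6,7,8,8a-hexahydronaphthalen-1(2H)-one F3, and DBU would move the double bond into conjugation to give 10. Me2AlCl destroys protons by losing methane, so the same C4–C5 bond is formed without a protic pathway.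

**Step 1.** The risk is insufficient discrimination between the two enantiotopic α-protons, together with partial equilibration of the enolate if unreacted ketone is present during warming. The fallback sets out from 1 and returns at 2. Compound 1 would be deprotonated at −78 °C or below with a chelating chiral lithium amide, lithium [1-phenyl-2-(piperidin-1-yl)ethyl](2,2,2-trifluoroethyl)amide of the configuration that removes the required proton, with Me3SiCl present from the start. This internal quench gives the silyl enol ether trimethyl{[(R)-4-isopropylcyclohex-1-en-1-yl]oxy}silane F4, which can be purified and its enantiomeric purity checked. MeLi (THF, 0 °C) would then regenerate 2, which is triflated as in step 1.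

**Step 6.** The risks are poor facial selectivity at C10, since the only control element is the remote C7 isopropyl acting through the ring B conformation, and slow addition to a tetrasubstituted enone. The fallback sets out from 10, returns at 11 and replaces substrate control by reagent control. Corey–Bakshi–Shibata reduction of 10 with the (R)-methyl oxazaborolidine and BH3·SMe2 should give the allylic alcohol (1S,7R)-7-isopropyl-1,2,3,4,5,6,7,8-octahydronaphthalen-1-ol F5, with the hydroxyl on the β face at C4. Hydroxyl-directed Simmons–Smith cyclopropanation (Et2Zn, CH2I2) would deliver the methylene to the β face of C5=C10 and give the cyclopropyl carbinol 7β-isopropyl-5β,10β-methanodecalin-4β-ol F6. Dess–Martin oxidation would give the cyclopropyl ketone 7β-isopropyl-5β,10β-methanodecalin-4-one F7. Li in NH3/THF should cleave the C5–CH2 bond, the one that overlaps with the carbonyl π system, leaving a β-methyl on C10 and the C4=C5 enolate; quenching with Me3SiCl/Et3N after removal of ammonia would give 11.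

**Step 7.** The risk is slow palladation at the fully substituted C5 next to the quaternary C10, with competing hydrolysis of the silyl enol ether to the saturated ketone. The fallback sets out from 11 and returns at 12. MeLi (THF, 0 °C) would give the lithium enolate lithium (4aR,7R)-7-isopropyl-4a-methyl-2,3,4,4a,5,6,7,8-octahydronaphthalen-1-olate F8. PhSeBr at −78 °C would give the selenide (4aR,7R)-7-isopropyl-4a-methyl-8a-(phenylselanyl)octahydronaphthalen-1(2H)-one F9. Oxidation with H2O2/pyridine and syn-elimination of the selenoxide, possible only towards C6, would give 12.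

**Step 8.** The risk is loss of stereocontrol at C5 and C6. Attack at C6 from the β face is the stereoelectronically axial mode and competes if the steric shielding by the angular methyl is weaker than assumed, and the C5 epimers may not equilibrate far enough towards the trans fusion. The fallback sets out from 12 and returns at 15, setting both centres by one stereospecific syn addition.
- Compound 12 would be ketalised without double-bond shift (1,2-bis(trimethylsilyloxy)ethane, cat. Me3SiOTf, CH2Cl2, −78 °C) to the ethylene ketal of 12, the spiro-dioxolane at C4 with the C5=C6 alkene retained, F10.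
- Hydroboration (BH3·THF, then NaOH/H2O2) from the α face, opposite the angular methyl, would place hydrogen on C5 and oxygen on C6 syn to each other, giving the 6α-hydroxy-5α-H ketal (4aR,7S,8S,8aS configuration in naphthalene numbering) F11.
- Pyridinium p-toluenesulfonate in acetone–H2O would release the β-hydroxy ketone (4aR,7S,8S,8aS)-8-hydroxy-7-isopropyl-4a-methyloctahydronaphthalen-1(2H)-one F12.
- Excess Cp2TiMe2 would methylenate F12 to 15, the hydroxyl being carried as its titanium alkoxide and released on work-up.

Further compounds

F1 | step 5 | 4-[(R)-4-isopropylcyclohex-1-en-1-yl]butanal | O=CCCCC1=CC[C@H](C(C)C)CC1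
F2 | step 5 | (7R)-7-isopropyl-1,2,3,4,6,7,8,8a-octahydronaphthalen-1-ol, mixture at C1 and C8a | OC1CCCC2=CC[C@@H](C(C)C)CC12
F3 | step 5 | (7R)-7-isopropyl-3,4,6,7,8,8a-hexahydronaphthalen-1(2H)-one, mixture at C8a | O=C1CCCC2=CC[C@@H](C(C)C)CC12
F4 | step 1 | trimethyl{[(R)-4-isopropylcyclohex-1-en-1-yl]oxy}silane | C[Si](C)(C)OC1=CC[C@H](C(C)C)CC1
F5 | step 6 | (1S,7R)-7-isopropyl-1,2,3,4,5,6,7,8-octahydronaphthalen-1-ol | O[C@H]1CCCC2=C1C[C@H](C(C)C)CC2
F6 | step 6 | 7β-isopropyl-5β,10β-methanodecalin-4β-ol (eudesmane numbering) | O[C@H]1CCC[C@@]23C[C@@]12C[C@H](C(C)C)CC3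
F7 | step 6 | 7β-isopropyl-5β,10β-methanodecalin-4-one (eudesmane numbering) | O=C1CCC[C@@]23C[C@@]12C[C@H](C(C)C)CC3
F8 | step 7 | lithium (4aR,7R)-7-isopropyl-4a-methyl-2,3,4,4a,5,6,7,8-octahydronaphthalen-1-olate | [Li+].[O-]C1=C2C[C@H](C(C)C)CC[C@@]2(C)CCC1
F9 | step 7 | (4aR,7R)-7-isopropyl-4a-methyl-8a-(phenylselanyl)octahydronaphthalen-1(2H)-one, mixture at C8a | O=C1CCC[C@]2(C)CC[C@@H](C(C)C)CC12[Se]c1ccccc1
F10 | step 8 | ethylene ketal of 12, (4aR,7S)-7-isopropyl-4a-methyl-3,4,4a,5,6,7-hexahydro-2H-spiro[naphthalene-1,2'-[1,3]dioxolane] | O1CCOC12CCC[C@]3(C)CC[C@@H](C(C)C)C=C23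
F11 | step 8 | (4aR,7S,8S,8aS)-7-isopropyl-4a-methyloctahydro-2H-spiro[naphthalene-1,2'-[1,3]dioxolan]-8-ol | O1CCOC12CCC[C@]3(C)CC[C@@H](C(C)C)[C@H](O)[C@@H]23
F12 | step 8 | (4aR,7S,8S,8aS)-8-hydroxy-7-isopropyl-4a-methyloctahydronaphthalen-1(2H)-one | O=C1CCC[C@]2(C)CC[C@@H](C(C)C)[C@H](O)[C@@H]12
A1 | alternative 1 | eudesm-4(15)-en-6α-ol, same structure as 15 | C=C1CCC[C@]2(C)CC[C@@H](C(C)C)[C@H](O)[C@@H]12
A2 | alternative 1 | (1S,2E,6E,10S)-3,7-dimethyl-10-(propan-2-yl)cyclodeca-2,6-dien-1-ol | CC(C)[C@@H]1CC/C(C)=C/CC/C(C)=C/[C@H]1O
A3 | alternative 2 | (6α,7β,10β)-eudesma-4,11-dien-6-ol | CC=1CCC[C@]2(C)CC[C@@H](C(C)=C)[C@H](O)C=12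
A4 | alternative 2 | (R)-2,6-dimethyl-6-(4-methylpent-3-en-1-yl)cyclohex-1-ene-1-carbaldehyde | O=CC1=C(C)CCC[C@]1(C)CCC=C(C)C
A5 | alternative 3 | (4aR,7S)-7-isopropyl-4a-methyl-3,4,4a,5,6,7-hexahydronaphthalen-1(2H)-one, same structure as 12 | O=C1CCC[C@]2(C)CC[C@@H](C(C)C)C=C12
A6 | alternative 3 | (3R)-3-methyl-2-methylidene-3-[(3S)-3-(propan-2-yl)pent-4-en-1-yl]cyclohexan-1-one | O=C1CCC[C@](C)(CC[C@@H](C(C)C)C=C)C1=C
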